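**Retrosynthetic overview**
1. Target 29 ⇒ (10S,11S)-epoxide 28 (bromide opens C10 with inversion) ⇒ aryl ketone 24 (C1 carbonyl removed through an ortho-quinone methide).
2. Key step: 24 ⇒ ester 23 by a macrocyclizing intramolecular Diels–Alder reaction (diene C4–C7 plus ynone C2≡C3), which forms the cyclohexadiene and the 15-membered lactone together and creates C7.
3. 23 ⇒ epoxy dienol 17 + ynone acid 22 (from 3-formyl-4-hydroxybenzoic acid).
4. 17 ⇒ (R)-5-acetylbutyrolactone 8 (C10 bought, D-glutamic acid series) + iodide 5 (C14 bought, from (S)-α-hydroxy-γ-butyrolactone); Felkin–Anh addition sets C11; lactone → diene; diol → epoxide.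
5. Ring order: oxirane (step 9), then cyclohexadiene and macrolactone together (step 16); the benzene ring is bought.

Assumption: locants follow the terpenoid skeleton (C1 benzylic carbon, C2–C7 cyclohexadiene with C7 the sp3 CH, C8–C14 chain, C15 isopropenyl carbon); the target is then (7S,10R,11S,14S).

**Route**

Step 1
Reactants: 1 (S)-3-hydroxydihydrofuran-2(3H)-one
Product: 2 (S)-3-(triisopropylsilyloxy)dihydrofuran-2(3H)-one
Conditions: TIPSOTf, 2,6-lutidine, CH2Cl2, 0 °C
Reagents that add atoms: triisopropylsilyl trifluoromethanesulfonate, CC(C)[Si](OS(=O)(=O)C(F)(F)F)(C(C)C)C(C)C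
Why: Silyl ether formation with a silyl triflate and a hindered base is routine for a secondary α-hydroxy lactone, leaves the bought C14 center untouched, and the bulky group is chosen so that it does not migrate in step 3.

Step 2
Reactants: 2 (S)-3-(triisopropylsilyloxy)dihydrofuran-2(3H)-one
Product: 3 (3S)-2-methyl-3-(triisopropylsilyloxy)tetrahydrofuran-2-ol (lactol form of the methyl ketone, anomer mixture)
Conditions: MeLi (1.05 equiv), THF, −78 °C; then H2O
Reagents that add atoms: methyllithium, [Li]C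
Why: Nucleophilic acyl addition of one equivalent of MeLi at −78 °C stops at the tetrahedral lithium lactolate, which gives the methyl ketone as its lactol on work-up.

Step 3
Reactants: 3 (3S)-2-methyl-3-(triisopropylsilyloxy)tetrahydrofuran-2-ol
Product: 4 (S)-4-methyl-3-(triisopropylsilyloxy)pent-4-en-1-ol
Conditions: Ph3PCH3Br, n-BuLi, THF, 0 °C → rt (3 equiv ylide)
Reagents that add atoms: methylidenetriphenylphosphorane (made in the flask from Ph3PCH3Br and n-BuLi), C=P(c1ccccc1)(c1ccccc1)c1ccccc1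
Why: Wittig methylenation of the ring-opened ketone tautomer builds the isopropenyl group, with excess ylide because the lactol OH consumes one equivalent, and C14 is not touched.

Step 4
Reactants: 4 (S)-4-methyl-3-(triisopropylsilyloxy)pent-4-en-1-ol
Product: 5 (S)-[(5-iodo-2-methylpent-1-en-3-yl)oxy]triisopropylsilane
Conditions: I2, PPh3, imidazole, CH2Cl2, 0 °C
Reagents that add atoms: iodine, I-I
Why: Appel-type iodination converts the primary alcohol into the iodide under neutral conditions without affecting the allylic silyl ether.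

Step 5
Reactants: 6 (R)-5-oxotetrahydrofuran-2-carboxylic acid
Product: 8 (R)-5-acetyldihydrofuran-2(3H)-one, via acid chloride 7 (not isolated)
Conditions: (COCl)2, DMF (cat.), CH2Cl2, 0 °C → rt; then Me2CuLi (from MeLi, CuI), Et2O, −78 °C
Reagents that add atoms: lithium dimethylcuprate Me2CuLi, [Li+].C[Cu-]C
Why: Acid chloride formation followed by acylation of the Gilman cuprate gives the methyl ketone without over-addition or epimerization of the α-acyloxy center C10 and leaves the lactone intact.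

Step 6
Reactants: 5 (S)-[(5-iodo-2-methylpent-1-en-3-yl)oxy]triisopropylsilane; 8 (R)-5-acetyldihydrofuran-2(3H)-one
Product: 11 (R)-5-[(2S,5S)-2-hydroxy-6-methyl-5-(triisopropylsilyloxy)hept-6-en-2-yl]dihydrofuran-2(3H)-one, via alkyllithium 9 (not isolated), via organocerium 10 (not isolated)
Conditions: 5, t-BuLi (2.1 equiv), Et2O, −78 °C; CeCl3, THF, −78 °C; then 8, −78 °C; then H2O
Reagents that add atoms: none
Why: Iodine–lithium exchange and transmetalation give a non-basic organocerium reagent that adds only to the ketone, and with the non-chelating lactone oxygen anti to the nucleophile (polar Felkin–Anh/Cornforth addition, attack past H and not past C9) the tertiary carbinol C11 forms as the (S)-epimer.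

Step 7
Reactants: 11 (R)-5-[(2S,5S)-2-hydroxy-6-methyl-5-(triisopropylsilyloxy)hept-6-en-2-yl]dihydrofuran-2(3H)-one
Product: 12 (5R)-5-[(2S,5S)-2-hydroxy-6-methyl-5-(triisopropylsilyloxy)hept-6-en-2-yl]tetrahydrofuran-2-ol (anomer mixture)
Conditions: i-Bu2AlH (2.2 equiv), CH2Cl2, −78 °C
Reagents that add atoms: none
Why: Partial reduction of the γ-lactone stops at the lactol because the aluminium hemiacetal is stable at −78 °C until work-up.

Step 8
Reactants: 12 (5R)-5-[(2S,5S)-2-hydroxy-6-methyl-5-(triisopropylsilyloxy)hept-6-en-2-yl]tetrahydrofuran-2-ol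
Product: 13 (2E,6R,7S,10S)-6,7-dihydroxy-2,7,11-trimethyl-10-(triisopropylsilyloxy)dodeca-2,11-dienal
Conditions: Ph3P=C(CH3)CHO, toluene, 90 °C
Reagents that add atoms: 2-(triphenylphosphoranylidene)propanal, CC(C=O)=P(c1ccccc1)(c1ccccc1)c1ccccc1
Why: Wittig olefination of the open hydroxy-aldehyde form of the lactol with the formyl-stabilized ylide gives the (E)-2-methyl enal selectively and frees the C10 hydroxyl.

Step 9
Reactants: 13 (2E,6R,7S,10S)-6,7-dihydroxy-2,7,11-trimethyl-10-(triisopropylsilyloxy)dodeca-2,11-dienal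
Product: 15 (2E)-2-methyl-5-[(2S,3S)-3-methyl-3-[(3S)-4-methyl-3-(triisopropylsilyloxy)pent-4-en-1-yl]oxiran-2-yl]pent-2-enal, via mesylate 14 (not isolated)
Conditions: MsCl, Et3N, CH2Cl2, −30 °C; then K2CO3, MeOH, 0 °C
Reagents that add atoms: none
Why: The secondary C10 alcohol is mesylated selectively over the tertiary C11 alcohol, and the C11 alkoxide then displaces the mesylate (intramolecular SN2, Williamson-type epoxide closure) with inversion at C10 to give the (10S,11S)-trans-epoxide before any base meets a free hydroxy enal.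

Step 10
Reactants: 15 (2E)-2-methyl-5-[(2S,3S)-3-methyl-3-[(3S)-4-methyl-3-(triisopropylsilyloxy)pent-4-en-1-yl]oxiran-2-yl]pent-2-enal
Product: 16 (2S,3S)-2-methyl-3-[(3E)-4-methylhexa-3,5-dien-1-yl]-2-[(3S)-4-methyl-3-(triisopropylsilyloxy)pent-4-en-1-yl]oxirane
Conditions: Ph3PCH3Br, n-BuLi, THF, −78 → 0 °C
Reagents that add atoms: methylidenetriphenylphosphorane (made in the flask from Ph3PCH3Br and n-BuLi), C=P(c1ccccc1)(c1ccccc1)c1ccccc1
Why: Wittig methylenation of the enal gives the (E)-1,3-diene without touching the epoxide.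

Step 11
Reactants: 16 (2S,3S)-2-methyl-3-[(3E)-4-methylhexa-3,5-dien-1-yl]-2-[(3S)-4-methyl-3-(triisopropylsilyloxy)pent-4-en-1-yl]oxirane
Product: 17 (3S)-2-methyl-5-[(2S,3S)-2-methyl-3-[(3E)-4-methylhexa-3,5-dien-1-yl]oxiran-2-yl]pent-1-en-3-ol
Conditions: Bu4NF, THF, rt
Reagents that add atoms: none
Why: Fluoride-mediated silyl ether cleavage frees the C14 alcohol under basic conditions that the epoxide tolerates.

Step 12
Reactants: 18 3-formyl-4-hydroxybenzoic acid
Product: 20 3-formyl-4-(triisopropylsilyloxy)benzoic acid, via silyl ester 19 (not isolated)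
Conditions: TIPSCl (2.3 equiv), imidazole, DMF, rt; then AcOH, THF/H2O
Reagents that add atoms: triisopropylsilyl chloride, CC(C)[Si](Cl)(C(C)C)C(C)C
Why: Silylation of phenol and acid followed by selective hydrolysis of the labile silyl ester gives the phenol-protected acid.

Step 13
Reactants: 20 3-formyl-4-(triisopropylsilyloxy)benzoic acid
Product: 21 3-(1-hydroxybut-2-yn-1-yl)-4-(triisopropylsilyloxy)benzoic acid (racemic carbinol)
Conditions: CH3C≡CMgBr (2.2 equiv), THF, −78 → −20 °C; then 1 M HCl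
Reagents that add atoms: 1-propynylmagnesium bromide, CC#C[Mg]Br
Why: Grignard 1,2-addition to the aldehyde (the first equivalent only deprotonates the acid) gives the propargylic alcohol, whose carbinol center is removed in the next step.

Step 14
Reactants: 21 3-(1-hydroxybut-2-yn-1-yl)-4-(triisopropylsilyloxy)benzoic acid
Product: 22 3-(but-2-ynoyl)-4-(triisopropylsilyloxy)benzoic acid
Conditions: Dess–Martin periodinane, CH2Cl2, rt
Reagents that add atoms: none
Why: Dess–Martin oxidation of the benzylic propargylic alcohol gives the ynone under neutral conditions.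

Step 15
Reactants: 17 (3S)-2-methyl-5-[(2S,3S)-2-methyl-3-[(3E)-4-methylhexa-3,5-dien-1-yl]oxiran-2-yl]pent-1-en-3-ol; 22 3-(but-2-ynoyl)-4-(triisopropylsilyloxy)benzoic acid
Product: 23 (3S)-2-methyl-5-[(2S,3S)-2-methyl-3-[(3E)-4-methylhexa-3,5-dien-1-yl]oxiran-2-yl]pent-1-en-3-yl 3-(but-2-ynoyl)-4-(triisopropylsilyloxy)benzoate
Conditions: DIC, DMAP (0.1 equiv), CH2Cl2, 0 °C
Reagents that add atoms: none
Why: Steglich esterification acylates the secondary allylic alcohol with retention at C14, while the silyl ether keeps the phenol from being acylated or cyclizing onto the ynone.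

Step 16
Reactants: 23 (3S)-2-methyl-5-[(2S,3S)-2-methyl-3-[(3E)-4-methylhexa-3,5-dien-1-yl]oxiran-2-yl]pent-1-en-3-yl 3-(but-2-ynoyl)-4-(triisopropylsilyloxy)benzoate
Product: 24 (7S,10S,11S,14S)-macrocyclic ketone (target skeleton with C1 as C=O, the 10,11-epoxide in place of the bromohydrin, phenol as triisopropylsilyl ether)
Conditions: toluene (2 mM), BHT (cat.), 140 °C, sealed tube, 48 h
Reagents that add atoms: none
Why: The intramolecular Diels–Alder reaction bonds C7 to C2 and C4 to C3 (orientation fixed by the tether, the ortho rule for the 1-alkyl diene and the β-methyl group of the ynone), forming the 1,4-cyclohexadiene and the 15-membered lactone at once; C7 is set by the diene face that the tether carrying the epoxide and C14 exposes, and the (7S)-macrolide is the isomer taken on after chromatography.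

Step 17
Reactants: 24 (7S,10S,11S,14S)-macrocyclic ketone
Product: 28 (7S,10S,11S,14S)-10,11-epoxy phenol macrolide, via free phenol 25 (not isolated), via ethyl carbonate 26 (not isolated), via quinone methide 27 (not isolated)
Conditions: Bu4NF (1.1 equiv), THF, −20 °C; then ClCO2Et; then NaBH4, H2O, 0 °C → rt
Reagents that add atoms: none
Why: Fluoride frees the phenoxide, which is trapped as its ethyl carbonate, and borohydride reduction of the ketone then triggers carbonate transfer and 1,4-elimination to an ortho-quinone methide that a second hydride reduces at C1 (deoxygenation of an ortho-hydroxyaryl ketone), leaving epoxide, lactone and C7 untouched.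

Step 18
Reactants: 28 (7S,10S,11S,14S)-10,11-epoxy phenol macrolide
Product: 29 target CNP0186361.2, (7S,10R,11S,14S)
Conditions: Li2NiBr4 (0.5 M in THF, 2 equiv), THF, 0 °C → rt; then H2O
Reagents that add atoms: dilithium tetrabromonickelate Li2NiBr4, [Li+].[Li+].Br[Ni-2](Br)(Br)Br
Why: Li2NiBr4 delivers soft bromide in an SN2 opening of the trisubstituted epoxide at the less substituted carbon C10 with inversion, giving the (10R)-bromide and the (11S)-tertiary alcohol with C11 untouched.

**Compound list**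
1 | (S)-3-hydroxydihydrofuran-2(3H)-one ((S)-α-hydroxy-γ-butyrolactone) | O[C@H]1CCOC1=O | starting material
2 | (S)-3-(triisopropylsilyloxy)dihydrofuran-2(3H)-one | CC(C)[Si](O[C@H]1CCOC1=O)(C(C)C)C(C)C | intermediate
3 | (3S)-2-methyl-3-(triisopropylsilyloxy)tetrahydrofuran-2-ol | CC1(O)OCC[C@@H]1O[Si](C(C)C)(C(C)C)C(C)C | intermediate
4 | (S)-4-methyl-3-(triisopropylsilyloxy)pent-4-en-1-ol | C=C(C)[C@H](CCO)O[Si](C(C)C)(C(C)C)C(C)C | intermediate
5 | (S)-[(5-iodo-2-methylpent-1-en-3-yl)oxy]triisopropylsilane | C=C(C)[C@H](CCI)O[Si](C(C)C)(C(C)C)C(C)C | intermediate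
6 | (R)-5-oxotetrahydrofuran-2-carboxylic acid | OC(=O)[C@H]1CCC(=O)O1 | starting material
7 | (R)-5-oxotetrahydrofuran-2-carbonyl chloride (not isolated) | ClC(=O)[C@H]1CCC(=O)O1 | intermediate
8 | (R)-5-acetyldihydrofuran-2(3H)-one | CC(=O)[C@H]1CCC(=O)O1 | intermediate
9 | [(3S)-4-methyl-3-(triisopropylsilyloxy)pent-4-en-1-yl]lithium (not isolated) | C=C(C)[C@H](CC[Li])O[Si](C(C)C)(C(C)C)C(C)C | intermediate
10 | dichloro[(3S)-4-methyl-3-(triisopropylsilyloxy)pent-4-en-1-yl]cerium (not isolated) | C=C(C)[C@H](CC[Ce](Cl)Cl)O[Si](C(C)C)(C(C)C)C(C)C | intermediate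
11 | (R)-5-[(2S,5S)-2-hydroxy-6-methyl-5-(triisopropylsilyloxy)hept-6-en-2-yl]dihydrofuran-2(3H)-one | C=C(C)[C@H](CC[C@](C)(O)[C@H]1CCC(=O)O1)O[Si](C(C)C)(C(C)C)C(C)C | intermediate
12 | (5R)-5-[(2S,5S)-2-hydroxy-6-methyl-5-(triisopropylsilyloxy)hept-6-en-2-yl]tetrahydrofuran-2-ol | C=C(C)[C@H](CC[C@](C)(O)[C@H]1CCC(O)O1)O[Si](C(C)C)(C(C)C)C(C)C | intermediate
13 | (2E,6R,7S,10S)-6,7-dihydroxy-2,7,11-trimethyl-10-(triisopropylsilyloxy)dodeca-2,11-dienal | O=C/C(C)=C/CC[C@@H](O)[C@@](C)(O)CC[C@H](O[Si](C(C)C)(C(C)C)C(C)C)C(C)=C | intermediate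
14 | C10 methanesulfonate of 13 (not isolated) | O=C/C(C)=C/CC[C@@H](OS(C)(=O)=O)[C@@](C)(O)CC[C@H](O[Si](C(C)C)(C(C)C)C(C)C)C(C)=C | intermediate
15 | (2E)-2-methyl-5-[(2S,3S)-3-methyl-3-[(3S)-4-methyl-3-(triisopropylsilyloxy)pent-4-en-1-yl]oxiran-2-yl]pent-2-enal | O=C/C(C)=C/CC[C@@H]1O[C@@]1(C)CC[C@H](O[Si](C(C)C)(C(C)C)C(C)C)C(C)=C | intermediate
16 | (2S,3S)-2-methyl-3-[(3E)-4-methylhexa-3,5-dien-1-yl]-2-[(3S)-4-methyl-3-(triisopropylsilyloxy)pent-4-en-1-yl]oxirane | C=C/C(C)=C/CC[C@@H]1O[C@@]1(C)CC[C@H](O[Si](C(C)C)(C(C)C)C(C)C)C(C)=C | intermediate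
17 | (3S)-2-methyl-5-[(2S,3S)-2-methyl-3-[(3E)-4-methylhexa-3,5-dien-1-yl]oxiran-2-yl]pent-1-en-3-ol | C=C/C(C)=C/CC[C@@H]1O[C@@]1(C)CC[C@H](O)C(C)=C | intermediate
18 | 3-formyl-4-hydroxybenzoic acid | O=Cc1cc(C(=O)O)ccc1O | starting material
19 | triisopropylsilyl 3-formyl-4-(triisopropylsilyloxy)benzoate (not isolated) | O=Cc1cc(C(=O)O[Si](C(C)C)(C(C)C)C(C)C)ccc1O[Si](C(C)C)(C(C)C)C(C)C | intermediate
20 | 3-formyl-4-(triisopropylsilyloxy)benzoic acid | O=Cc1cc(C(=O)O)ccc1O[Si](C(C)C)(C(C)C)C(C)C | intermediate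
21 | 3-(1-hydroxybut-2-yn-1-yl)-4-(triisopropylsilyloxy)benzoic acid (racemic) | CC#CC(O)c1cc(C(=O)O)ccc1O[Si](C(C)C)(C(C)C)C(C)C | intermediate
22 | 3-(but-2-ynoyl)-4-(triisopropylsilyloxy)benzoic acid | CC#CC(=O)c1cc(C(=O)O)ccc1O[Si](C(C)C)(C(C)C)C(C)C | intermediate
23 | ester of 17 with 22 (Diels–Alder precursor) | C=C/C(C)=C/CC[C@@H]1O[C@@]1(C)CC[C@H](OC(=O)c1ccc(O[Si](C(C)C)(C(C)C)C(C)C)c(C(=O)C#CC)c1)C(C)=C | intermediate
24 | (7S,10S,11S,14S)-macrocyclic ketone: target skeleton with C1 as C=O, 10,11-epoxide, phenol as triisopropylsilyl ether | C=C(C)[C@@H]1CC[C@]2(C)O[C@H]2CC[C@H]3C(C)=CCC(C)=C3C(=O)c4cc(ccc4O[Si](C(C)C)(C(C)C)C(C)C)C(=O)O1 | intermediate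
25 | free phenol of 24 (not isolated) | C=C(C)[C@@H]1CC[C@]2(C)O[C@H]2CC[C@H]3C(C)=CCC(C)=C3C(=O)c4cc(ccc4O)C(=O)O1 | intermediate
26 | aryl ethyl carbonate of 25 (not isolated) | C=C(C)[C@@H]1CC[C@]2(C)O[C@H]2CC[C@H]3C(C)=CCC(C)=C3C(=O)c4cc(ccc4OC(=O)OCC)C(=O)O1 | intermediate
27 | ortho-quinone methide (C1=C exocyclic, ring carbonyl in place of the phenol; not isolated) | C=C(C)[C@@H]1CC[C@]2(C)O[C@H]2CC[C@H]3C(C)=CCC(C)=C3C=C4C=C(C=CC4=O)C(=O)O1 | intermediate
28 | (7S,10S,11S,14S)-10,11-epoxy phenol macrolide (target with the epoxide in place of the bromohydrin) | C=C(C)[C@@H]1CC[C@]2(C)O[C@H]2CC[C@H]3C(C)=CCC(C)=C3Cc4cc(ccc4O)C(=O)O1 | intermediate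
29 | CNP0186361.2, (7S,10R,11S,14S) | C=C(C)[C@@H]1CC[C@](C)(O)[C@H](Br)CC[C@H]2C(C)=CCC(C)=C2Cc2cc(ccc2O)C(=O)O1 | target

**Totals and risks**

Total step count: 18. Longest linear sequence: 14 steps (1–4, 6–11, 15–18), from (S)-α-hydroxy-γ-butyrolactone.

Most likely to fail, first: step 16. An unactivated 1,2-disubstituted diene must find a β-methyl ynone at 2 mM, so oligomerization or no reaction is possible. The facial selectivity at C7 rests only on the conformation of the tether and cannot be predicted with confidence; the 7-epimer may form in quantity and must then be separated. The fallback sets out from 22 and 16 and comes back at 25. Acid 22 is esterified with 2-(trimethylsilyl)ethanol (DIC, DMAP) to the 2-(trimethylsilyl)ethyl ynone ester F1. F1 is heated with diene 16 (toluene, 2 M, 110 °C) in an intermolecular Diels–Alder reaction to the open-chain cyclohexadienyl ketone F2; both C7 epimers are expected and are separated here or after ring closure. Excess Bu4NF removes both silyl ethers and the silylethyl ester to give the seco acid F3. Shiina macrolactonization (2-methyl-6-nitrobenzoic anhydride, DMAP, Et3N, CH2Cl2, 1 mM) then closes the lactone; the phenol is hydrogen-bonded to the C1 ketone and stays free. This gives 25, which is taken on with ClCO2Et and NaBH4 as in step 17.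

Second: step 17. The skipped dienone has acidic C4 protons and may isomerize or aromatize under fluoride, and hydride could add to the quinone methide at C3 instead of C1. The fallback sets out from 24 and comes back at 28. The ketone is reduced first (NaBH4, CeCl3·7H2O, MeOH, −40 °C) to the benzylic alcohol F4, which is acetylated (Ac2O, pyridine, DMAP) to the benzylic acetate F5. Bu4NF is then added in the presence of NaBH4: the phenoxide expels the acetate to give quinone methide 27, which is reduced in the flask to 28, so no free phenoxide ever coexists with the dienone.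

Third: step 6. The Felkin–Anh selectivity at C11 may be modest or follow the chelate sense, and the cerium reagent may touch the lactone or erode C10. The fallback sets out from 5 and 7 and comes back at 11. Zinc is inserted into 5 (Zn, LiCl, THF) to give the alkylzinc iodide F6, which is acylated with acid chloride 7 (Pd(PPh3)4 cat., THF, 0 °C) to the chain ketone F7. The methyl group is added last (MeMgBr, CH2Cl2/Et2O, −78 °C). With the two carbon groups introduced in the reverse order, a chelate-type facial bias now gives the same (11S)-carbinol 11, and no basic organometallic meets the epimerizable ketone 8. This helps only if step 6 shows chelate-type selectivity; it does not rescue an unselective addition.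

Further compounds
F1 | step 16 | 2-(trimethylsilyl)ethyl 3-(but-2-ynoyl)-4-(triisopropylsilyloxy)benzoate | CC#CC(=O)c1cc(C(=O)OCC[Si](C)(C)C)ccc1O[Si](C(C)C)(C(C)C)C(C)C
F2 | step 16 | intermolecular Diels–Alder adduct of F1 with 16, (7S)-isomer shown | C=C(C)[C@H](CC[C@]1(C)O[C@H]1CC[C@H]1C(C)=CCC(C)=C1C(=O)c1cc(C(=O)OCC[Si](C)(C)C)ccc1O[Si](C(C)C)(C(C)C)C(C)C)O[Si](C(C)C)(C(C)C)C(C)C
F3 | step 16 | seco acid (free C14 alcohol, free phenol, free carboxylic acid, C1 ketone) | C=C(C)[C@@H](O)CC[C@]1(C)O[C@H]1CC[C@H]1C(C)=CCC(C)=C1C(=O)c1cc(C(=O)O)ccc1O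
F4 | step 17 | C1 alcohol of 24 (carbinol epimers) | C=C(C)[C@@H]1CC[C@]2(C)O[C@H]2CC[C@H]3C(C)=CCC(C)=C3C(O)c4cc(ccc4O[Si](C(C)C)(C(C)C)C(C)C)C(=O)O1
F5 | step 17 | C1 acetate of F4 | C=C(C)[C@@H]1CC[C@]2(C)O[C@H]2CC[C@H]3C(C)=CCC(C)=C3C(OC(C)=O)c4cc(ccc4O[Si](C(C)C)(C(C)C)C(C)C)C(=O)O1
F6 | step 6 | iodo[(3S)-4-methyl-3-(triisopropylsilyloxy)pent-4-en-1-yl]zinc | C=C(C)[C@H](CC[Zn]I)O[Si](C(C)C)(C(C)C)C(C)C
F7 | step 6 | (R)-5-[(4S)-5-methyl-4-(triisopropylsilyloxy)hex-5-enoyl]dihydrofuran-2(3H)-one | C=C(C)[C@H](CCC(=O)[C@H]1CCC(=O)O1)O[Si](C(C)C)(C(C)C)C(C)C
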